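**Retrosynthetic overview**

1. Numbering used in the text: C1 enone C=O, C2=C3 (C3 carries a methyl), cyclobutane C4–C5–C11–C10, C6 = CMe2, C7 (methacrylate), C8 (CH2), C9 (isobutyrate), C10 quaternary (methyl), C11 the CH α to C1.
2. The target comes from a 7-hydroxy-1,9-diketone: an Evans–Tishchenko reaction with methacrolein reduces C9 anti to O7 and acylates O7, and isobutyrylation finishes.
3. Key disconnection, two bridges at once: C2=C3 and C10–C11. The tricycle comes from a monocyclic cycloheptanone with cis acetyl (on C4) and 3-phosphono-2-oxopropyl (on C5) groups, by intramolecular Horner–Wadsworth–Emmons olefination and then oxidative coupling of two enolates in one flask. Enabling feature: the C1 ketone lies between both new bonds (C2 and C11 are its two α-carbons), C3 is its 1,5-carbonyl partner, and C10 is the α-carbon of a C9 ketone, so C10–C11 is the central bond of a 1,4-diketone (two carbons of like polarity); the cis-fused six/seven bicycle formed first holds C11 over C10.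
4. The cycloheptanone comes from eucarvone (from carvone): Jacobsen epoxidation and SmI2 opening (C7–O), α′-alkylation (C5), ethynylation and Babler–Dauben transposition (C9=O, C3), hydration, hydrogenation (C4, C10).
5. Ring order: seven-membered ring first, then the cyclohexenone and the cyclobutane together in the key step.

Key step: step 14

**Route**

Step 1
Reactants: 1 (R)-carvone
Product: 2 (5R)-5-(2-bromopropan-2-yl)-2-methylcyclohex-2-en-1-one
Conditions: HBr (33% in AcOH), 0 °C
Reagents that add atoms: hydrogen bromide, Br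
Why: Markovnikov ionic addition of HBr to the electron-rich isopropenyl alkene, the enone alkene being deactivated; the stereocentre is untouched and is erased in step 2.

Step 2
Reactants: 2 carvone hydrobromide
Product: 3 eucarvone (2,6,6-trimethylcyclohepta-2,4-dien-1-one)
Conditions: KOH, MeOH, reflux
Reagents that add atoms: none
Why: the α′-enolate displaces the tertiary bromide (1,3-elimination to the carenone) and the derived dienolate opens the cyclopropane with ring expansion, the classical eucarvone synthesis; no stereocentre remains.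

Step 3
Reactants: 3 eucarvone
Product: 4 (4R,5S)-4,5-epoxy-2,6,6-trimethylcyclohept-2-en-1-one
Conditions: (R,R)-(salen)MnCl [(R,R)-N,N′-bis(3,5-di-tert-butylsalicylidene)cyclohexane-1,2-diamine manganese chloride, 5 mol%], aq. NaOCl (pH 11), 4-phenylpyridine N-oxide, CH2Cl2, 0 °C
Reagents that add atoms: sodium hypochlorite, [Na+].[O-]Cl
Why: Jacobsen epoxidation attacks the electron-richer cis-disubstituted γ,δ-alkene (conjugated on one side, quaternary carbon on the other, as in 2,2-dimethylchromene) and not the enone alkene; the catalyst sets C7 and C8, and the (R,R) enantiomer is expected to give the shown epoxide by the chromene analogy.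

Step 4
Reactants: 4 epoxy dienone
Product: 6 (5R)-5-hydroxy-2,6,6-trimethylcyclohept-2-en-1-one, via deconjugated hydroxy enone 5 (not isolated)
Conditions: SmI2 (2.1 equiv), THF–MeOH, −78 °C; then DBU (0.2 equiv), CH2Cl2, rt
Reagents that add atoms: none
Why: SmI2 reduction of a vinylogous epoxy ketone cleaves the allylic C8–O bond through the ketyl and dienolate, the C7–O bond is not touched so its configuration is kept, and DBU moves the alkene back into conjugation.

Step 5
Reactants: 6 hydroxy enone
Product: 7 (5R)-5-[(tert-butyldimethylsilyl)oxy]-2,6,6-trimethylcyclohept-2-en-1-one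
Conditions: TBSOTf, 2,6-lutidine, CH2Cl2, −78 → 0 °C
Reagents that add atoms: tert-butyldimethylsilyl triflate, CC(C)(C)[Si](C)(C)OS(=O)(=O)C(F)(F)F
Why: silylation of the hindered secondary alcohol protects it through the enolate, Grignard and chromium steps.

Step 6
Reactants: 8 diethyl (2-oxopropyl)phosphonate
Product: 9 diethyl [(1E)-2-ethoxyprop-1-en-1-yl]phosphonate
Conditions: HC(OEt)3, EtOH, H2SO4 (cat.), reflux, then distillation
Reagents that add atoms: triethyl orthoformate, CCOC(OCC)OCC
Why: acid-catalysed ketalization and loss of ethanol give the conjugated push–pull enol ether, the E isomer being the thermodynamic one.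

Step 7
Reactants: 9 enol ether phosphonate
Product: 10 diethyl [(1E)-3-bromo-2-ethoxyprop-1-en-1-yl]phosphonate
Conditions: NBS, AIBN (cat.), PhCF3, 80 °C
Reagents that add atoms: N-bromosuccinimide, O=C1CCC(=O)N1Br
Why: Wohl–Ziegler bromination at the only allylic methyl group gives a masked 3-phosphono-2-oxopropyl electrophile.

Step 8
Reactants: 7 silyloxy enone; 10 allylic bromide
Product: 11 (5R,7S)-5-[(tert-butyldimethylsilyl)oxy]-7-[(2E)-3-(diethoxyphosphoryl)-2-ethoxyprop-2-en-1-yl]-2,6,6-trimethylcyclohept-2-en-1-one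
Conditions: LDA, THF, −78 °C; then 10, DMPU, −78 → −30 °C
Reagents that add atoms: none
Why: kinetic α′-deprotonation (C5 is the only sp3 α-carbon) and SN2 alkylation by the allylic bromide; the electrophile should enter anti to the silyloxy group across the gem-dimethyl carbon, which sets C5 trans to O7.

Step 9
Reactants: 11 alkylated enone
Product: 12 (5R,7S)-5-[(tert-butyldimethylsilyl)oxy]-7-[(2E)-3-(diethoxyphosphoryl)-2-ethoxyprop-2-en-1-yl]-1-ethynyl-2,6,6-trimethylcyclohept-2-en-1-ol (both C1 epimers)
Conditions: ethynylmagnesium bromide, CeCl3, THF, −78 → 0 °C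
Reagents that add atoms: ethynylmagnesium bromide, C#C[Mg]Br
Why: organocerium 1,2-addition to the hindered enone carbonyl without enolization; the new carbinol centre is irrelevant because it becomes sp2 in step 10.

Step 10
Reactants: 12 tertiary allylic propargylic alcohol
Product: 13 (4R,6R)-6-[(tert-butyldimethylsilyl)oxy]-4-[(2E)-3-(diethoxyphosphoryl)-2-ethoxyprop-2-en-1-yl]-3-ethynyl-2,5,5-trimethylcyclohept-2-en-1-one
Conditions: pyridinium chlorochromate [C5H5NH][CrO3Cl], NaOAc, 4 Å MS, CH2Cl2, rt
Reagents that add atoms: pyridinium chlorochromate, [O-][Cr](=O)(=O)Cl.c1cc[nH+]cc1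
Why: Babler–Dauben oxidative transposition: the chromate ester shifts across the only allyl system to C9 and is oxidized there, which places the ketone at C9 and the alkynyl carbon on C4.

Step 11
Reactants: 13 enynone
Product: 14 (4S,6R)-3-acetyl-6-[(tert-butyldimethylsilyl)oxy]-4-[3-(diethoxyphosphoryl)-2-oxopropyl]-2,5,5-trimethylcyclohept-2-en-1-one
Conditions: Ph3PAuNTf2 (2 mol%), H2O, 1,4-dioxane, 60 °C; then 1 M aq. HCl, THF, 0 °C
Reagents that add atoms: water, O
Why: gold-catalysed Markovnikov hydration of the terminal alkyne gives the acetyl group (C3 and its methyl) and brief acid hydrolysis of the enol ether frees the β-ketophosphonate, while the hindered silyl ether should survive.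

Step 12
Reactants: 14 enedione
Product: 15 (2S,3S,4R,6R)-3-acetyl-6-[(tert-butyldimethylsilyl)oxy]-4-[3-(diethoxyphosphoryl)-2-oxopropyl]-2,5,5-trimethylcycloheptan-1-one
Conditions: H2 (1 atm), Pd/C, EtOAc, rt
Reagents that add atoms: none
Why: syn hydrogenation of the activated tetrasubstituted enedione alkene from the face opposite the adjacent C5 side chain delivers both hydrogens anti to it, so the acetyl group on C4 ends cis to the side chain.

Step 13
Reactants: 15 silyl ether
Product: 16 (2S,3S,4R,6R)-3-acetyl-4-[3-(diethoxyphosphoryl)-2-oxopropyl]-6-hydroxy-2,5,5-trimethylcycloheptan-1-one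
Conditions: HF·pyridine, THF, 0 °C → rt
Reagents that add atoms: none
Why: acidic fluoride cleaves the Si–O bond without the retro-aldol or β-elimination that basic fluoride could cause in a β-hydroxy ketone.

Step 14
Reactants: 16 hydroxy triketone phosphonate
Product: 18 (4R,5S,7R,10R,11R)-7-hydroxylongipin-2-ene-1,9-dione, via cis-fused bicyclic hydroxy enedione 17 (not isolated)
Conditions: NaH (1.05 equiv), THF (high dilution), 0 → 40 °C; then −78 °C, LDA (3.3 equiv), 1 h; then Fe(acac)3 (2.2 equiv), −78 °C → rt; H2O
Reagents that add atoms: none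
Why: Deprotonation of the β-ketophosphonate and intramolecular Horner–Wadsworth–Emmons olefination of the C4 acetyl group (carbanion C2 adds to the C3 carbonyl in a 6-exo-trig closure, then diethyl phosphate is lost) gives the C2=C3 enone regiospecifically as a cis-fused bicyclo[5.4.0]undecenone; LDA then forms the lithium alkoxide, the kinetic cross-conjugated dienolate at C11 and the C10 enolate of the C9 ketone, and trivalent iron oxidizes the more electron-rich tetrasubstituted C10 enolate to an α-keto radical that adds to the C11 enolate carbon (enolexo 4-exo-trig), the ketyl radical anion being oxidized by the second equivalent. The closest known reaction types are the ketophosphonate cyclohexenone annulation and the Fe(acac)3- or copper-mediated intramolecular oxidative heterocoupling of two carbonyl enolates to 1,4-diketones, which also closes small rings. C10 and C11 are set by the ring system alone: C11 hangs from C5 on the same face of the seven-membered ring as the C4 substituent, so it can reach only that face of the planar C10 enolate, which forces the C10 methyl to the opposite face and the C11 hydrogen toward the four-carbon bridge. The step needs α′- rather than γ-deprotonation of the enone (kinetic conditions), enolization of the C9 ketone toward C10 rather than C8 (C8 lies next to the lithium alkoxide and the C10 enolate is the more substituted one) and intra- rather than intermolecular coupling (high dilution, with C10 and C11 held close by the cis ring fusion). The product is a kinetic trap, because neither bridgehead α-carbon (C4, C11) can enolize and so neither new bond can be undone by retro-Michael or retro-aldol pathways.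

Step 15
Reactants: 18 tricyclic β-hydroxy ketone
Product: 19 (4R,5S,7R,9R,10R,11R)-9-hydroxy-1-oxolongipin-2-en-7-yl 2-methylprop-2-enoate
Conditions: methacrolein (8 equiv), SmI2 (0.3 equiv), THF, −10 °C
Reagents that add atoms: methacrolein, C=C(C)C=O
Why: Evans–Tishchenko reaction: the hemiacetal of the C7 hydroxyl and the aldehyde delivers hydride to the C9 ketone through a samarium-chelated chair, which gives the 1,3-anti alcohol at C9 and leaves the aldehyde as the methacrylate on O7; the C1 enone has no directing hydroxyl and is not reduced.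

Step 16
Reactants: 19 hydroxy methacrylate
Product: 20 (4R,5S,7R,9R,10R,11R)-9-(2-methylpropanoyloxy)-1-oxolongipin-2-en-7-yl 2-methylprop-2-enoate (CNP0214356.1)
Conditions: isobutyric anhydride, DMAP, Et3N, CH2Cl2, rt
Reagents that add atoms: isobutyric anhydride, CC(C)C(=O)OC(=O)C(C)C
Why: DMAP-catalysed acylation of the remaining hindered secondary alcohol; the methacrylate and the enone are inert to these conditions.

**Compound list**

1 | (R)-carvone | CC(=C)[C@@H]1CC=C(C)C(=O)C1 | starting material
2 | (5R)-5-(2-bromopropan-2-yl)-2-methylcyclohex-2-en-1-one | CC(C)(Br)[C@@H]1CC=C(C)C(=O)C1 | intermediate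
3 | eucarvone, 2,6,6-trimethylcyclohepta-2,4-dien-1-one | CC1=CC=CC(C)(C)CC1=O | intermediate
4 | (4R,5S)-4,5-epoxy-2,6,6-trimethylcyclohept-2-en-1-one | O2[C@@H]1[C@H]2C=C(C)C(=O)CC1(C)C | intermediate
5 | (5R)-5-hydroxy-2,6,6-trimethylcyclohept-3-en-1-one (C2 epimers, not isolated) | O[C@@H]1C=CC(C)C(=O)CC1(C)C | intermediate
6 | (5R)-5-hydroxy-2,6,6-trimethylcyclohept-2-en-1-one | O[C@@H]1CC=C(C)C(=O)CC1(C)C | intermediate
7 | (5R)-5-[(tert-butyldimethylsilyl)oxy]-2,6,6-trimethylcyclohept-2-en-1-one | CC(C)(C)[Si](C)(C)O[C@@H]1CC=C(C)C(=O)CC1(C)C | intermediate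
8 | diethyl (2-oxopropyl)phosphonate | CC(=O)CP(=O)(OCC)OCC | starting material
9 | diethyl [(1E)-2-ethoxyprop-1-en-1-yl]phosphonate | CCO/C(C)=C/P(=O)(OCC)OCC | intermediate
10 | diethyl [(1E)-3-bromo-2-ethoxyprop-1-en-1-yl]phosphonate | CCO/C(CBr)=C/P(=O)(OCC)OCC | intermediate
11 | (5R,7S)-5-silyloxy-7-[(2E)-3-(diethoxyphosphoryl)-2-ethoxyprop-2-en-1-yl]-2,6,6-trimethylcyclohept-2-en-1-one (side chain trans to the silyloxy group) | CC(C)(C)[Si](C)(C)O[C@@H]1CC=C(C)C(=O)[C@@H](C/C(OCC)=C\P(=O)(OCC)OCC)C1(C)C | intermediate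
12 | 1-ethynyl carbinol of 11 (C1 epimers) | CC(C)(C)[Si](C)(C)O[C@@H]1CC=C(C)C(O)(C#C)[C@@H](C/C(OCC)=C\P(=O)(OCC)OCC)C1(C)C | intermediate
13 | (4R,6R)-6-silyloxy-4-[(2E)-3-(diethoxyphosphoryl)-2-ethoxyprop-2-en-1-yl]-3-ethynyl-2,5,5-trimethylcyclohept-2-en-1-one | CC(C)(C)[Si](C)(C)O[C@@H]1CC(=O)C(C)=C(C#C)[C@@H](C/C(OCC)=C\P(=O)(OCC)OCC)C1(C)C | intermediate
14 | (4S,6R)-3-acetyl-6-silyloxy-4-[3-(diethoxyphosphoryl)-2-oxopropyl]-2,5,5-trimethylcyclohept-2-en-1-one | CC(C)(C)[Si](C)(C)O[C@@H]1CC(=O)C(C)=C(C(C)=O)[C@@H](CC(=O)CP(=O)(OCC)OCC)C1(C)C | intermediate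
15 | (2S,3S,4R,6R)-3-acetyl-6-silyloxy-4-[3-(diethoxyphosphoryl)-2-oxopropyl]-2,5,5-trimethylcycloheptan-1-one (acetyl cis to the side chain, both trans to the silyloxy group) | CC(C)(C)[Si](C)(C)O[C@@H]1CC(=O)[C@@H](C)[C@@H](C(C)=O)[C@@H](CC(=O)CP(=O)(OCC)OCC)C1(C)C | intermediate
16 | (2S,3S,4R,6R)-3-acetyl-4-[3-(diethoxyphosphoryl)-2-oxopropyl]-6-hydroxy-2,5,5-trimethylcycloheptan-1-one | O[C@@H]1CC(=O)[C@@H](C)[C@@H](C(C)=O)[C@@H](CC(=O)CP(=O)(OCC)OCC)C1(C)C | intermediate
17 | cis-fused 8-hydroxy-4,5,9,9-tetramethyl-hexahydrobenzo[7]annulene-2,6-dione (C3=C4 enone; ring-fusion hydrogens and hydroxyl on one face, C5 methyl on the other; not isolated) | O[C@@H]1CC(=O)[C@@H](C)[C@H]2C(C)=CC(=O)C[C@H]2C1(C)C | intermediate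
18 | (4R,5S,7R,10R,11R)-7-hydroxylongipin-2-ene-1,9-dione | O[C@@H]1CC(=O)[C@@]2(C)[C@@H]3C(=O)C=C(C)[C@H]2[C@@H]3C1(C)C | intermediate
19 | (4R,5S,7R,9R,10R,11R)-9-hydroxy-1-oxolongipin-2-en-7-yl 2-methylprop-2-enoate | C=C(C)C(=O)O[C@@H]1C[C@@H](O)[C@@]2(C)[C@@H]3C(=O)C=C(C)[C@H]2[C@@H]3C1(C)C | intermediate
20 | (4R,5S,7R,9R,10R,11R)-9-(2-methylpropanoyloxy)-1-oxolongipin-2-en-7-yl 2-methylprop-2-enoate | C=C(C)C(=O)O[C@@H]1C[C@@H](OC(=O)C(C)C)[C@@]2(C)[C@@H]3C(=O)C=C(C)[C@H]2[C@@H]3C1(C)C | target

**Step count**

Total step count: 16. Longest linear sequence: 14 steps (steps 1–5 and 8–16).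

**Steps most likely to fail**

1. Step 14. What may go wrong: the ring ketone may enolize toward C8 instead of C10, so that coupling closes the wrong ring or the lithium aldolate opens by retro-aldol cleavage. The strained four-membered ring closure may also lose to intermolecular coupling or α-oxidation. Fallback, from 16 back to 18: mesylation and elimination (MsCl, Et3N, CH2Cl2, 0 °C) remove the C7 oxygen and give the cyclohept-2-enone 6-acetyl-5-[3-(diethoxyphosphoryl)-2-oxopropyl]-4,4,7-trimethylcyclohept-2-en-1-one F1, whose ring ketone has C10 as its only enolizable α-carbon. The same one-flask sequence (NaH; LDA, 2.2 equiv; Fe(acac)3) should then give longipina-2,7-diene-1,9-dione F2. Copper-catalysed conjugate borylation of the less substituted enone (CuCl, NaOtBu, a chiral ferrocenyl bisphosphine, B2pin2, MeOH, THF) under catalyst control gives the 7-boryl diketone F3, which is oxidized in the same flask (NaBO3) to 18.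

2. Step 8. What may go wrong: poor facial selectivity of the alkylation, because the silyloxy group is separated from the enolate carbon by the quaternary carbon, and proton transfer or O-alkylation at the hindered enolate. Fallback, from 7 back to 11: condensation with (R)-1-amino-2-(methoxymethyl)pyrrolidine (RAMP, TsOH cat., benzene, reflux) gives the RAMP hydrazone of 7, F4. Azaenolate formation (LDA) and alkylation with 10 under auxiliary control (Enders alkylation) give the alkylated hydrazone F5. Saturated aqueous oxalic acid in Et2O releases 11 and the auxiliary.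

3. Step 15. What may go wrong: slow hemiacetal formation or hydride transfer with the unsaturated aldehyde, polymerization or reduction of methacrolein by samarium, and acyl migration between O7 and O9. Fallback, from 18 to 20: the Evans–Tishchenko reaction with acetaldehyde (SmI2 cat., THF, −10 °C) gives the 7-acetate 9-alcohol F6. Isobutyric anhydride and DMAP give the 7-acetate 9-isobutyrate F7. Selective methanolysis of the less hindered acetate (K2CO3, MeOH, 0 °C) gives the 7-alcohol 9-isobutyrate F8, and methacrylic anhydride, DMAP and Et3N give 20.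

**Further compounds**

F1 | step 14 | 6-acetyl-5-[3-(diethoxyphosphoryl)-2-oxopropyl]-4,4,7-trimethylcyclohept-2-en-1-one (stereocentres as in 16) | C1=CC(=O)[C@@H](C)[C@@H](C(C)=O)[C@@H](CC(=O)CP(=O)(OCC)OCC)C1(C)C
F2 | step 14 | (4R,5S,10R,11R)-longipina-2,7-diene-1,9-dione | C1=CC(=O)[C@@]2(C)[C@@H]3C(=O)C=C(C)[C@H]2[C@@H]3C1(C)C
F3 | step 14 | 7-(4,4,5,5-tetramethyl-1,3,2-dioxaborolan-2-yl)longipin-2-ene-1,9-dione (boron on the face of the later hydroxyl) | CC1(C)OB(OC1(C)C)[C@@H]1CC(=O)[C@@]2(C)[C@@H]3C(=O)C=C(C)[C@H]2[C@@H]3C1(C)C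
F4 | step 8 | RAMP hydrazone of 7 | CC(C)(C)[Si](C)(C)O[C@@H]1CC=C(C)C(=NN2CCC[C@@H]2COC)CC1(C)C
F5 | step 8 | RAMP hydrazone of 11 | CC(C)(C)[Si](C)(C)O[C@@H]1CC=C(C)C(=NN2CCC[C@@H]2COC)[C@@H](C/C(OCC)=C\P(=O)(OCC)OCC)C1(C)C
F6 | step 15 | 9-hydroxy-1-oxolongipin-2-en-7-yl acetate | CC(=O)O[C@@H]1C[C@@H](O)[C@@]2(C)[C@@H]3C(=O)C=C(C)[C@H]2[C@@H]3C1(C)C
F7 | step 15 | 7-acetoxy-1-oxolongipin-2-en-9-yl 2-methylpropanoate | CC(=O)O[C@@H]1C[C@@H](OC(=O)C(C)C)[C@@]2(C)[C@@H]3C(=O)C=C(C)[C@H]2[C@@H]3C1(C)C
F8 | step 15 | 7-hydroxy-1-oxolongipin-2-en-9-yl 2-methylpropanoate | O[C@@H]1C[C@@H](OC(=O)C(C)C)[C@@]2(C)[C@@H]3C(=O)C=C(C)[C@H]2[C@@H]3C1(C)C
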